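The plan cuts the C2=C3 double bond of the furan ring. The methyl-bearing C3 derives from the carbonyl carbon of an aryl methyl ketone. The aryl-bearing C2 derives from the carbonyl carbon of the aroyl ester on the adjacent phenol oxygen, which is already O1 attached to C7a. Low-valent titanium joins these two carbons and removes both carbonyl oxygens. A single operation thus closes the furan ring onto a benzene ring that already holds its C5, C6 and C7 substituents, with no regiochemical choice left. The precursor is 3-allyl-2,4-dihydroxy-5-methoxyacetophenone esterified on both hydroxyls with 3,4,5-trimethoxybenzoyl groups. The ester at the future C6 merely masks that phenol and is hydrolysed last.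

Key step: step 6

Remark: the target has no stereocentre and no configured double bond. The sp3 centres in 8 and 12 are transient and racemic, and 12 is a formal drawing of the titanium-bound coupling product.

Step 1
Reactants: 1 isovanillin (3-hydroxy-4-methoxybenzaldehyde)
Product: 3 4-methoxybenzene-1,3-diol (4-methoxyresorcinol), via 3-hydroxy-4-methoxyphenyl formate 2 (not isolated)
Conditions: mCPBA, CH2Cl2, 0 °C to rt; then MeOH, cat. HCl, rt, under Ar
Reagents that add atoms: mCPBA (3-chloroperoxybenzoic acid), O=C(OO)c1cccc(Cl)c1
Why: Baeyer–Villiger oxidation: in the peracid adduct of the aldehyde the aryl group, made electron-rich by the para methoxy group, migrates to oxygen faster than hydride, and the labile aryl formate 2 is then cleaved by acid-catalysed transesterification with methanol, which keeps the oxidation-prone diol away from base and air.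

Step 2
Reactants: 3 4-methoxybenzene-1,3-diol; 4 acetic acid
Product: 5 1-(2,4-dihydroxy-5-methoxyphenyl)ethanone
Conditions: AcOH, BF3·OEt2 (as solvent), 85 °C; aq. NaOAc work-up
Reagents that add atoms: acetic acid (4), CC(=O)O
Why: Friedel–Crafts acylation promoted by BF3: the carbon ortho to one hydroxyl and para to the other is the most activated unhindered position of 3, and the hydrogen-bonded ortho-hydroxy ketone that results is deactivated towards a second acylation.

Step 3
Reactants: 5 1-(2,4-dihydroxy-5-methoxyphenyl)ethanone; 6 allyl bromide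
Product: 7 1-[4-(allyloxy)-2-hydroxy-5-methoxyphenyl]ethanone
Conditions: allyl bromide (1.05 equiv), K2CO3 (1.1 equiv), acetone, reflux
Reagents that add atoms: allyl bromide (6), C=CCBr
Why: Williamson ether synthesis: the hydroxyl para to the acetyl group is the more acidic and the freely accessible one, whereas the ortho hydroxyl is held in a hydrogen bond to the ketone oxygen, so a weak base and one equivalent of 6 should alkylate the para oxygen only.

Step 4
Reactants: 7 1-[4-(allyloxy)-2-hydroxy-5-methoxyphenyl]ethanone
Product: 9 1-(3-allyl-2,4-dihydroxy-5-methoxyphenyl)ethanone, via ortho-dienone 8 (not isolated)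
Conditions: N,N-diethylaniline, 200 °C, Ar; dilute HCl wash
Reagents that add atoms: none
Why: Aromatic Claisen rearrangement ([3,3]-sigmatropic shift): of the two carbons ortho to the allyloxy group one carries the methoxy group and offers no hydrogen for rearomatisation, so the reversible shift is drained through dienone 8 at the CH between the two oxygens, which tautomerises to phenol 9.

Step 5
Reactants: 9 1-(3-allyl-2,4-dihydroxy-5-methoxyphenyl)ethanone; 10 3,4,5-trimethoxybenzoyl chloride
Product: 11 4-acetyl-2-allyl-6-methoxy-1,3-phenylene bis(3,4,5-trimethoxybenzoate)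
Conditions: 10 (2.4 equiv), Et3N (3 equiv), cat. DMAP (4-dimethylaminopyridine), CH2Cl2, 0 °C to rt
Reagents that add atoms: 3,4,5-trimethoxybenzoyl chloride (10), COc1cc(C(Cl)=O)cc(OC)c1OC
Why: DMAP-catalysed O-acylation (nucleophilic catalysis) is strong enough to esterify even the crowded, hydrogen-bonded hydroxyl, while tertiary amines at or below room temperature do not enolise the ketone, so the Baker–Venkataraman acyl shift stays out of reach and one reagent installs both the reacting ester and the mask for the C6 oxygen.

Step 6
Reactants: 11 4-acetyl-2-allyl-6-methoxy-1,3-phenylene bis(3,4,5-trimethoxybenzoate)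
Product: 13 7-allyl-5-methoxy-3-methyl-2-(3,4,5-trimethoxyphenyl)-1-benzofuran-6-yl 3,4,5-trimethoxybenzoate, via titanium diolate 12 (not isolated)
Conditions: TiCl3 (6 equiv), Zn dust (12 equiv), THF, reflux (pre-reduction); then 11 in THF by syringe pump (high dilution), reflux; aq. K2CO3, filtration through kieselguhr
Reagents that add atoms: none
Why: Divalent titanium, made in the flask from TiCl3 and Zn, transfers electrons to the aryl ketone, the most easily reduced carbonyl group of 11, and the titanium-bound carbon so formed adds to the carbonyl carbon of the ester on the ortho oxygen to give diolate 12. More of the reagent then pulls both oxygens off 12 as TiOCl2, which leaves the C2=C3 double bond and thereby the aromatic furan, whose O1 is the former ester oxygen. The closest known reaction type is the intramolecular McMurry ketone–ester coupling, which is established for ortho-acyloxyaryl ketones as an entry to 2,3-disubstituted benzofurans. The furan ring closes in the 5-exo-trig mode, since C3 attacks an ester C=O whose oxygen stays outside the new ring C3–C3a–C7a–O1–C2, and no stereocentre is created because the two centres of 12 vanish on deoxygenation. The step must tell two identical aroyl esters apart and must beat bimolecular ketone coupling: only the ester ortho to the acetyl group lies within reach of the reduced carbon, the other one sits para across the ring, and slow addition at high dilution holds the bimolecular path down. The isolated terminal alkene is not reduced by this reagent and, being meta to the reacting carbon, cannot be reached by it either.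

Step 7
Reactants: 13 7-allyl-5-methoxy-3-methyl-2-(3,4,5-trimethoxyphenyl)-1-benzofuran-6-yl 3,4,5-trimethoxybenzoate
Product: 14 7-allyl-5-methoxy-3-methyl-2-(3,4,5-trimethoxyphenyl)-1-benzofuran-6-ol (target)
Conditions: LiOH, THF/MeOH/H2O, rt, Ar; then 1 M HCl; aq. NaHCO3 wash
Reagents that add atoms: none
Why: Saponification: the aryl ester has a good phenoxide leaving group and is cleaved by hydroxide at room temperature, conditions under which the allyl double bond does not move into conjugation and the methyl ethers and the benzofuran are untouched.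

Compound list
1 | isovanillin (3-hydroxy-4-methoxybenzaldehyde) | COc1ccc(C=O)cc1O | starting material
2 | 3-hydroxy-4-methoxyphenyl formate | COc1ccc(OC=O)cc1O | intermediate
3 | 4-methoxybenzene-1,3-diol | COc1ccc(O)cc1O | intermediate
4 | acetic acid | CC(=O)O | starting material
5 | 1-(2,4-dihydroxy-5-methoxyphenyl)ethanone | CC(=O)c1cc(OC)c(O)cc1O | intermediate
6 | allyl bromide | C=CCBr | starting material
7 | 1-[4-(allyloxy)-2-hydroxy-5-methoxyphenyl]ethanone | CC(=O)c1cc(OC)c(OCC=C)cc1O | intermediate
8 | 4-acetyl-6-allyl-5-hydroxy-2-methoxycyclohexa-2,4-dien-1-one (racemic) | CC(=O)C1=C(O)C(CC=C)C(=O)C(OC)=C1 | intermediate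
9 | 1-(3-allyl-2,4-dihydroxy-5-methoxyphenyl)ethanone | CC(=O)c1cc(OC)c(O)c(CC=C)c1O | intermediate
10 | 3,4,5-trimethoxybenzoyl chloride | COc1cc(C(Cl)=O)cc(OC)c1OC | starting material
11 | 4-acetyl-2-allyl-6-methoxy-1,3-phenylene bis(3,4,5-trimethoxybenzoate) (key-step precursor) | CC(=O)c1cc(OC)c(OC(=O)c2cc(OC)c(OC)c(OC)c2)c(CC=C)c1OC(=O)c1cc(OC)c(OC)c(OC)c1 | intermediate
12 | dichlorotitanium chelate of the cis-2,3-diolate of 7-allyl-5-methoxy-3-methyl-2-(3,4,5-trimethoxyphenyl)-2,3-dihydro-1-benzofuran-6-yl 3,4,5-trimethoxybenzoate (cis-fused, racemic) | CC12O[Ti](Cl)(Cl)OC1(c1cc(OC)c(OC)c(OC)c1)Oc1c2cc(OC)c(OC(=O)c2cc(OC)c(OC)c(OC)c2)c1CC=C | intermediate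
13 | 7-allyl-5-methoxy-3-methyl-2-(3,4,5-trimethoxyphenyl)-1-benzofuran-6-yl 3,4,5-trimethoxybenzoate (key-step product) | C=CCc1c(OC(=O)c2cc(OC)c(OC)c(OC)c2)c(OC)cc2c(C)c(-c3cc(OC)c(OC)c(OC)c3)oc12 | intermediate
14 | 7-allyl-5-methoxy-3-methyl-2-(3,4,5-trimethoxyphenyl)-1-benzofuran-6-ol | C=CCc1c(O)c(OC)cc2c(C)c(-c3cc(OC)c(OC)c(OC)c3)oc12 | target

Total step count: 7
Longest linear sequence: 7 steps (1 to 14)

Steps most likely to fail

1. Step 6.
- **Risk:** Bimolecular pinacol-type coupling or plain reduction of the ketone may outrun ring closure. The Lewis-acidic titanium and zinc chlorides may also strip the ortho ester before it can couple. Loss of the C6 ester alone would be harmless, since step 7 removes it anyway.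
- **Fallback:** It sets out from 9 and comes back at 13, and it makes the same C2=C3 bond by an intramolecular Wittig reaction. Ketone 9 would be reduced (NaBH4, THF/MeOH, 0 °C) to racemic 2-allyl-4-(1-hydroxyethyl)-6-methoxybenzene-1,3-diol F1. This is used crude and converted with PPh3·HBr in refluxing MeCN into racemic [1-(3-allyl-2,4-dihydroxy-5-methoxyphenyl)ethyl]triphenylphosphonium bromide F2. Heating F2 with 10 and Et3N in toluene should acylate both hydroxyls to the bis(aroyloxy)phosphonium bromide F3. Deprotonation of F3 gives the phosphorus ylide F4, which closes onto the neighbouring ester carbonyl to give 13.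

2. Step 5.
- **Risk:** The hydroxyl wedged between the acetyl and allyl groups is hydrogen-bonded and crowded, so acylation may stall after the first ester. Forcing it with stronger base invites migration of the aroyl group to the acetyl methyl carbon.
- **Fallback:** It sets out from 7 and comes back at 11, and it changes the order of events so that this oxygen is esterified while its second neighbour is still a hydrogen. Phenol 7 would be acylated with one equivalent of 10 (Et3N, cat. DMAP, CH2Cl2) to 2-acetyl-5-(allyloxy)-4-methoxyphenyl 3,4,5-trimethoxybenzoate F5. Heating F5 in diphenyl ether at about 200 °C should bring about the Claisen rearrangement through the ortho-dienone F6. This gives 6-acetyl-2-allyl-3-hydroxy-4-methoxyphenyl 3,4,5-trimethoxybenzoate F7. Its new, unchelated hydroxyl is then acylated with 10 under the same mild conditions to give 11.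

3. Step 4.
- **Risk:** At about 200 °C the freshly formed ortho-allylphenol may add a hydroxyl across its own alkene. The double bond may also drift into conjugation with the ring, or the electron-rich material may decompose on long heating.
- **Fallback:** It sets out from 5 and comes back at 11, replaces steps 3 to 5, and makes the aryl–allyl bond by cross-coupling instead of a sigmatropic shift. Ketone 5 would be iodinated at its only activated free carbon, the one between the two hydroxyls (I2, HIO3, aq. EtOH), to 1-(2,4-dihydroxy-3-iodo-5-methoxyphenyl)ethanone F8. Both hydroxyls are aroylated with 10 as in step 5 to 4-acetyl-2-iodo-6-methoxy-1,3-phenylene bis(3,4,5-trimethoxybenzoate) F9. A Stille coupling with allyltributylstannane (Pd(PPh3)4, DMF, 80 °C) should then deliver 11.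

Further compounds
F1 | step 6 | 2-allyl-4-(1-hydroxyethyl)-6-methoxybenzene-1,3-diol (racemic) | CC(O)c1cc(OC)c(O)c(CC=C)c1O
F2 | step 6 | [1-(3-allyl-2,4-dihydroxy-5-methoxyphenyl)ethyl]triphenylphosphonium bromide (racemic) | CC(c1cc(OC)c(O)c(CC=C)c1O)[P+](c1ccccc1)(c1ccccc1)c1ccccc1.[Br-]
F3 | step 6 | {1-[3-allyl-5-methoxy-2,4-bis(3,4,5-trimethoxybenzoyloxy)phenyl]ethyl}triphenylphosphonium bromide (racemic) | CC(c1cc(OC)c(OC(=O)c2cc(OC)c(OC)c(OC)c2)c(CC=C)c1OC(=O)c1cc(OC)c(OC)c(OC)c1)[P+](c1ccccc1)(c1ccccc1)c1ccccc1.[Br-]
F4 | step 6 | {1-[3-allyl-5-methoxy-2,4-bis(3,4,5-trimethoxybenzoyloxy)phenyl]ethylidene}triphenylphosphorane | CC(c1cc(OC)c(OC(=O)c2cc(OC)c(OC)c(OC)c2)c(CC=C)c1OC(=O)c1cc(OC)c(OC)c(OC)c1)=P(c1ccccc1)(c1ccccc1)c1ccccc1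
F5 | step 5 | 2-acetyl-5-(allyloxy)-4-methoxyphenyl 3,4,5-trimethoxybenzoate | CC(=O)c1cc(OC)c(OCC=C)cc1OC(=O)c1cc(OC)c(OC)c(OC)c1
F6 | step 5 | 2-acetyl-6-allyl-4-methoxy-5-oxocyclohexa-1,3-dien-1-yl 3,4,5-trimethoxybenzoate (racemic) | CC(=O)C1=C(OC(=O)c2cc(OC)c(OC)c(OC)c2)C(CC=C)C(=O)C(OC)=C1
F7 | step 5 | 6-acetyl-2-allyl-3-hydroxy-4-methoxyphenyl 3,4,5-trimethoxybenzoate | CC(=O)c1cc(OC)c(O)c(CC=C)c1OC(=O)c1cc(OC)c(OC)c(OC)c1
F8 | step 4 | 1-(2,4-dihydroxy-3-iodo-5-methoxyphenyl)ethanone | CC(=O)c1cc(OC)c(O)c(I)c1O
F9 | step 4 | 4-acetyl-2-iodo-6-methoxy-1,3-phenylene bis(3,4,5-trimethoxybenzoate) | CC(=O)c1cc(OC)c(OC(=O)c2cc(OC)c(OC)c(OC)c2)c(I)c1OC(=O)c1cc(OC)c(OC)c(OC)c1
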